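Palisadin B is disconnected at C3 of ring B, the oxepene: this methyl-bearing alkene carbon lies between O-bearing C2 and vinylic C4–H, and removing it contracts ring B to a six-membered 2-methyl enol ether that bromonium cyclization of (E)-geranylacetone delivers with ring A and its three stereocentres complete. The key step reinserts that carbon as dibromocarbene: cyclopropanation of the enol ether C=C and opening of the shared bond enlarge the dihydropyran to the oxepene in one operation, placing bromine on C3 (exchanged for methyl) and an exocyclic methylene on C2 (hydroborated to the CH2Br arm). Its precursor is the trans-fused 6-bromo-2,5,5,8a-tetramethylhexahydrochromene.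

Key step: step 2

Assumption: the sense of induction of the chiral Lewis base in step 1 is taken to depend on the catalyst antipode alone, so the antipode that leads to the (4aS,6S,8aS) series is chosen in a trial run (both antipodes are accessible from (R)- and (S)-BINOL).

Step 1
Reactants: 1 (E)-geranylacetone [(5E)-6,10-dimethylundeca-5,9-dien-2-one]
Product: 2 (4aS,6S,8aS)-6-bromo-2,5,5,8a-tetramethyl-4a,5,6,7,8,8a-hexahydro-4H-chromene
Conditions: DBDMH (1.05 equiv), chiral BINOL-derived thiophosphoramide Lewis base (10 mol %), toluene/CH2Cl2, −78 °C; Na2S2O3, Et3N quench at −78 °C; filtration through basic Al2O3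
Reagents that add atoms: 1,3-dibromo-5,5-dimethylhydantoin (DBDMH), CC1(C)N(Br)C(=O)N(Br)C1=O
Why: Enantioselective bromonium-induced polyene cyclization under chiral Lewis base catalysis, in which catalyst-bound Br+ is delivered to one face of the terminal C9=C10 alkene, the (E)-C5=C6 alkene attacks C10 through a chair-like transition state with anti addition (hence trans ring fusion and equatorial bromine, all three stereocentres following from the catalyst-controlled face and the alkene geometry), and the ketone oxygen captures the C6 cation before loss of a C3 proton gives the endocyclic enol ether.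

Step 2
Reactants: 2 (4aS,6S,8aS)-6-bromo-2,5,5,8a-tetramethyl-4a,5,6,7,8,8a-hexahydro-4H-chromene; 3 bromoform
Product: 5 (5aS,7S,9aS)-3,7-dibromo-6,6,9a-trimethyl-2-methylidene-2,5,5a,6,7,8,9,9a-octahydro-1-benzoxepine, via gem-dibromocyclopropane 4 (not isolated)
Conditions: CHBr3 (1.5 equiv), KOt-Bu (3 equiv), pentane, −25 °C; then 0 → 35 °C
Reagents that add atoms: bromoform 3, BrC(Br)Br
Why: KOt-Bu deprotonates bromoform and α-elimination of bromide releases dibromocarbene, which adds in a concerted [2+1] cheletropic step to C2=C3 of 2, the only alkene and a strongly nucleophilic trisubstituted enol ether, closing the three-membered ring of 4. On warming, the bromine of 4 that is endo to the pyran ring ionizes in concert with disrotatory opening of the shared C2–C3 bond, O1 and C4 turning inward, to give a cis-allyl cation that is an oxocarbenium ion at the former C2 and holds the inserted, still brominated carbon between that carbon and the former C3; KOt-Bu then removes a proton from the methyl group on the oxocarbenium carbon to give the 2-methylidene bromodiene 5. The closest known reaction type is the dihalocarbene ring expansion of dihydropyrans and glycals to halogenated oxepines, and the proton-loss ending parallels the amine-mediated formation of 2-silyloxy-1,3-dienes from enones and silyl triflates. The seven-membered ring is therefore not formed by a new cyclization but by 6→7 ring enlargement through cleavage of the bond shared by the two small rings, the only ring closure being the cheletropic cyclopropanation. No stereocentre is created: both cyclopropane diastereomers carry an endo bromine and converge on the same planar cation, and C4a, C6 and C8a of 2 (C5a, C7 and C9a of 5) are untouched, the equatorial secondary bromide having no antiperiplanar hydrogen for base-induced elimination. The step needs site-selective carbene addition, cleavage of the shared and not a peripheral cyclopropane bond, and loss of the methyl proton in place of capture of the cation; the single electron-rich alkene secures the first, the ring oxygen (which stabilizes only the cation from shared-bond opening) the second, and the third follows because the methyl hydrogens are the only ones α to the oxocarbenium carbon while that fully substituted carbon, flanked by C–Br and the quaternary C9a–O, is shielded from tert-butoxide, the carbene being consumed cold before 4 opens so that the enol ether of 5 is not cyclopropanated in turn.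

Step 3
Reactants: 5 (5aS,7S,9aS)-3,7-dibromo-6,6,9a-trimethyl-2-methylidene-2,5,5a,6,7,8,9,9a-octahydro-1-benzoxepine; 6 methylzinc chloride
Product: 7 (5aS,7S,9aS)-7-bromo-3,6,6,9a-tetramethyl-2-methylidene-2,5,5a,6,7,8,9,9a-octahydro-1-benzoxepine
Conditions: CH3ZnCl (2 equiv, 2 M in THF), Pd(PPh3)4 (5 mol %), THF, 45 °C; NaHCO3 work-up
Reagents that add atoms: methylzinc chloride 6, C[Zn]Cl
Why: Negishi cross-coupling, in which zerovalent palladium inserts selectively into the vinylic sp2 C–Br bond of the bromodiene (the hindered secondary sp3 C–Br bond next to the quaternary carbon is inert to Pd(PPh3)4 and to the mild, non-basic organozinc) and transmetalation followed by reductive elimination installs the C3 methyl without harming the acid-labile dienyl ether.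

Step 4
Reactants: 7 (5aS,7S,9aS)-7-bromo-3,6,6,9a-tetramethyl-2-methylidene-2,5,5a,6,7,8,9,9a-octahydro-1-benzoxepine
Product: 9 [(2R,5aS,7S,9aS)-7-bromo-3,6,6,9a-tetramethyl-2,5,5a,6,7,8,9,9a-octahydro-1-benzoxepin-2-yl]methanol, via B-alkyl-9-BBN adduct 8 (not isolated)
Conditions: 9-BBN (1.5 equiv), THF, 0 → 23 °C; then 3 M NaOH, 30% H2O2, 0 °C
Reagents that add atoms: hydrogen peroxide, OO (the oxygen of 9); 9-borabicyclo[3.3.1]nonane, B1C2CCCC1CCC2 (boron and bicycle are held only in 8, and only hydrogen stays in 9)
Why: Hydroboration–oxidation of an exocyclic enol ether as practised for C-glycosides, in which the bulky 9-BBN attacks only the terminal 1,1-disubstituted alkene (boron to CH2 on steric and electronic grounds, the trisubstituted C3=C4 alkene being left) from the face opposite the pseudo-axial C9a methyl, so that the syn-delivered hydrogen at C2 is anti to that methyl (2R) and the CH2OH arm ends cis to it.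

Step 5
Reactants: 9 [(2R,5aS,7S,9aS)-7-bromo-3,6,6,9a-tetramethyl-2,5,5a,6,7,8,9,9a-octahydro-1-benzoxepin-2-yl]methanol
Product: 10 palisadin B, (2R,5aS,7S,9aS)-7-bromo-2-(bromomethyl)-3,6,6,9a-tetramethyl-2,5,5a,6,7,8,9,9a-octahydro-1-benzoxepine
Conditions: CBr4 (1.5 equiv), PPh3 (1.6 equiv), 2,6-lutidine (0.2 equiv), CH2Cl2, 0 °C
Reagents that add atoms: carbon tetrabromide, BrC(Br)(Br)Br
Why: Appel reaction, in which the primary alcohol is activated as its alkoxyphosphonium ion and displaced by bromide in an SN2 step at the unhindered CH2 carbon, so that no stereocentre is involved and the alkene, the allylic ether and the secondary bromide survive the near-neutral conditions.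

Compound list
1 | (E)-geranylacetone, (5E)-6,10-dimethylundeca-5,9-dien-2-one | CC(C)=CCC/C(C)=C/CCC(C)=O | starting material
2 | (4aS,6S,8aS)-6-bromo-2,5,5,8a-tetramethyl-4a,5,6,7,8,8a-hexahydro-4H-chromene (trans-fused, equatorial Br, endocyclic C2=C3 enol ether) | CC1=CC[C@H]2C(C)(C)[C@@H](Br)CC[C@]2(C)O1 | intermediate
3 | bromoform | BrC(Br)Br | starting material
4 | gem-dibromocyclopropane of 2: CBr2 bridging C2 and C3 of the dihydropyran (7,7-dibromo-1-methyl-2-oxabicyclo[4.1.0]heptane unit trans-fused to ring A, ring-A centres as in 2, both cyclopropane diastereomers) | CC12C(C1(Br)Br)C[C@H]1C(C)(C)[C@@H](Br)CC[C@]1(C)O2 | intermediate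
5 | (5aS,7S,9aS)-3,7-dibromo-6,6,9a-trimethyl-2-methylidene-2,5,5a,6,7,8,9,9a-octahydro-1-benzoxepine | BrC1=CC[C@H]2C(C)(C)[C@@H](Br)CC[C@]2(C)OC1=C | intermediate
6 | methylzinc chloride | C[Zn]Cl | starting material
7 | (5aS,7S,9aS)-7-bromo-3,6,6,9a-tetramethyl-2-methylidene-2,5,5a,6,7,8,9,9a-octahydro-1-benzoxepine | CC1=CC[C@H]2C(C)(C)[C@@H](Br)CC[C@]2(C)OC1=C | intermediate
8 | 9-{[(2S,5aS,7S,9aS)-7-bromo-3,6,6,9a-tetramethyl-2,5,5a,6,7,8,9,9a-octahydro-1-benzoxepin-2-yl]methyl}-9-borabicyclo[3.3.1]nonane (C2–H anti to the C9a methyl; 2S only by priority change, same geometry as 9) | CC1=CC[C@H]2C(C)(C)[C@@H](Br)CC[C@]2(C)O[C@H]1CB1C2CCCC1CCC2 | intermediate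
9 | [(2R,5aS,7S,9aS)-7-bromo-3,6,6,9a-tetramethyl-2,5,5a,6,7,8,9,9a-octahydro-1-benzoxepin-2-yl]methanol | CC1=CC[C@H]2C(C)(C)[C@@H](Br)CC[C@]2(C)O[C@H]1CO | intermediate
10 | palisadin B, (2R,5aS,7S,9aS)-7-bromo-2-(bromomethyl)-3,6,6,9a-tetramethyl-2,5,5a,6,7,8,9,9a-octahydro-1-benzoxepine | CC1=CC[C@H]2C(C)(C)[C@@H](Br)CC[C@]2(C)O[C@H]1CBr | target

Total step count: 5. Longest linear sequence: 5 steps (1 to 10).

Steps most likely to fail

Step 2. The cyclopropane may begin to open while carbene is still being generated, so that the new exocyclic enol ether is cyclopropanated a second time. The oxocarbenium ion may also lose a ring proton at C5 instead of the methyl proton, be captured by tert-butoxide, or fragment at the tertiary C9a–O bond. The fallback sets out from 2 and separates ring opening from its termination. The carbene is added at −30 °C and the cold pentane solution is filtered from the salts. The crude cyclopropane 4 is then opened in K2CO3/MeOH at 40 °C, the alkoxide-capture mode of this ring expansion. This should give the mixed methyl ketal (5aS,7S,9aS)-3,7-dibromo-2-methoxy-2,6,6,9a-tetramethyl-2,5,5a,6,7,8,9,9a-octahydro-1-benzoxepine F1 as C2 epimers, a stable compound that can be purified. Me3SiOTf/i-Pr2NEt in CH2Cl2 (−78 → 0 °C) then ionizes the methoxy group and removes the methyl proton under kinetic control, the established conversion of ketals into enol ethers. The route is rejoined at 5.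

Step 1. Enantiofacial discrimination may be poor, because the chiral Lewis base has a ketone and not an aryl or phenol terminator to work with. The electron-rich enol ether may also be consumed by residual N–Br reagent as it forms. The fallback sets out from 1 and uses racemic brominative cyclization with 2,4,4,6-tetrabromocyclohexa-2,5-dienone in CH3NO2 at 0 °C, the classical reagent type for bromonium cyclization of geranyl derivatives. This gives the racemic enol ether rac-6-bromo-2,5,5,8a-tetramethyl-4a,5,6,7,8,8a-hexahydro-4H-chromene F2. Preparative HPLC on an amylose tris(3,5-dimethylphenylcarbamate) phase (hexane/i-PrOH with 0.1% Et3N) separates the enantiomers. The (4aS,6S,8aS) antipode rejoins the route at 2.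

Step 4. The borane may approach the face syn to the angular methyl, giving the C2 epimer, or the β-alkoxy organoborane may fragment with opening of ring B. The fallback sets out from 7 and reverses the order of oxidation and reduction. Dimethyldioxirane in acetone/CH2Cl2 at −78 °C should epoxidize the enol ether alkene from the face opposite the C9a methyl. This gives the spiro-epoxide at C2 of ring B, (R) at the spiro carbon with the oxirane oxygen anti to the C9a methyl, F3. i-Bu2AlH in CH2Cl2 at −78 °C then binds the oxirane oxygen, opens it to the oxocarbenium ion and delivers hydride to C2 on that same face, as in the epoxidation–reduction of cyclic enol ethers used for fused polyethers. The route is rejoined at 9.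

Further compounds
F1 | step 2 | (5aS,7S,9aS)-3,7-dibromo-2-methoxy-2,6,6,9a-tetramethyl-2,5,5a,6,7,8,9,9a-octahydro-1-benzoxepine (C2 epimers) | COC1(C)C(Br)=CC[C@H]2C(C)(C)[C@@H](Br)CC[C@]2(C)O1
F2 | step 1 | racemic 6-bromo-2,5,5,8a-tetramethyl-4a,5,6,7,8,8a-hexahydro-4H-chromene, (4aS,6S,8aS) and (4aR,6R,8aR) in equal parts | CC1=CC[C@H]2C(C)(C)[C@@H](Br)CC[C@]2(C)O1.CC1=CC[C@@H]2C(C)(C)[C@H](Br)CC[C@@]2(C)O1
F3 | step 4 | spiro-epoxide of 7 at C2, (R) at the spiro carbon, oxirane oxygen anti to the C9a methyl | CC1=CC[C@H]2C(C)(C)[C@@H](Br)CC[C@]2(C)O[C@@]13CO3
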